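A chain cannot be made or lost in this flask without spending free monomer, since every step thought possible that touches monomer in chains takes one. So the free monomer left caps any later gain. It is what to watch in the repeat, though it is not read directly.

the same everywhere: free monomer 0.10 M; initiator 10 mol%

| charge | transfer agent | temperature | remark | time |
|---|---|---|---|---|
| teal | 0.030 M | 0 °C | the very flask that is asked about, followed so far |  |
| green | 0.030 M | −5 °C | run made earlier |  |
| flask | 0.0300 M | 0 °C |  | 15 min |

| run | time / min | monomer in chains / % |
|---|---|---|
| teal | 1.00 | 18.2 |
| teal | 2.00 | 27.0 |
| teal | 3.00 | 28.2 |
| teal | 6.00 | 29.6 |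
| teal | 12.0 | 27.7 |
| green | 1.00 | 13.6 |
| green | 2.00 | 25.1 |
| green | 3.00 | 29.0 |
| green | 6.00 | 33.0 |
| green | 12.0 | 31.9 |

(scatter of a reading: 0.5 percentage points)

- a species is counted by the free monomer in it: one side product counts as two
- monomer in chains that was removed still counts
- steps thought possible: free monomer + initiator -> living end + monomer in chains; free monomer + living end -> monomer in chains + living end; living end + transfer agent -> dead chain; free monomer + monomer in chains -> side product; initiator <-> dormant form
- additions bring no volume worth counting

- beta: at 15 min take out 90 % of the monomer in chains then present, then wait 30 min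
- epsilon: change nothing and wait 30 min more
- delta: at 15 min raise the temperature by 10 K, then wait 30 min
- theta: at 15 min add initiator, 50.0 % of the amount charged, then wait 30 min

* monomer in chains, in percent of the free monomer first charged, at 15 min
* the remedy with the largest gain of monomer in chains, or "none" below 2 percentage points (beta / epsilon / delta / theta / none)
* monomer in chains present, with what was taken out counted in, in percent of the free monomer first charged, after beta
* monomer in chains present, with what was taken out counted in, in percent of the free monomer first charged, after delta

We read a ladder from the teal run. The first rung is the rise: the gain in the first minute is 0.182 min⁻¹ of the charge, and at that speed the peak reading takes 1.63 min. The next rung is our look at 15 min, later than the rise, so the teal flask is then on its slow stretch. There the readings drop by 1.9 percentage points, with a scatter of 0.5 points per reading, so the late fall is 0.00317 min⁻¹. The last rung is the peak divided by that fall, 93.5 min, longer than the look plus the wait.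

Both speeds carry the factor c(free monomer), so time drops out of their ratio. We assume that loss per free monomer runs about as fast as the first gain per free monomer. This is a guess, and a slower loss means more free monomer. The ratio then estimates the share of the charge still free during the late fall, and we call it the room, late fall over first gain: 1.74 %. That is below the bar of 2 points. We therefore commit to "none", and to about 27.7 % of monomer in chains at the look, and the same after beta and after delta.

The forecast gives 26.8 %, theta, 26 % and 13 %. It reckons “with free monomer near 65%” at the look.

The flask gives 27.4 %, none, 27.3 % and 27.1 %.

    free monomer + initiator → living end + monomer in chains (k = 0.220 M⁻¹ s⁻¹, Ea = 47.0 kJ mol⁻¹)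
    free monomer + living end → monomer in chains + living end, rate k2*[living end]*[free monomer] (k = 1.00 M⁻¹ s⁻¹, Ea = 36.0 kJ mol⁻¹)
    living end + transfer agent → dead chain (kL = 0.130 M⁻¹ s⁻¹, Ea = 35.0 kJ mol⁻¹)
    free monomer + monomer in chains → side product (k = 0.140 M⁻¹ s⁻¹, Ea = 55.0 kJ mol⁻¹)
    initiator ⇌ dormant form (K = 3.00, k = 0.00360 s⁻¹, Ea = 84.0 kJ mol⁻¹, ΔH = −85.0 kJ mol⁻¹)
    (constants at 0 °C)

The two part on free monomer, the limiting reagent. Against the forecast's 65, the flask holds 3.06 % at 7.50 min and 0.301 % at 15.0 min. Our room of 1.74 % lies below the first and above the second. The neighbouring flask has a quarter of the initiator, 2.5 mol%. Its room, read from its simulated state, is 28 %, more than in our flask. It holds 2.23 % monomer in chains and 70.0 % side product, and its initiator is down to 0.91 % of its charge.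

All runs were computed on assumed constants, and the scatter is random.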